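**Retrosynthetic overview**
1. Target 14 ⇒ spiro-epoxide 12 + α-methylene-γ-butyrolactone 13 (C11–C12 bond and butenolide C=C formed in one new cobalt-catalysed step).
2. 12 ⇒ C9 ketone 10 (methylenation, then α-face epoxidation fixes the 9α-oxygen).
3. 10 ⇒ Δ5-alkene 8 (trans-diaxial bromoacetoxylation and radical debromination give 6β-OAc and 5α-H) ⇒ enedione 6 (C4 gem-dimethylation, C3 reduction).
4. 6 ⇒ (S)-Hajos–Parrish ketone 5 by one-carbon ring expansion of the cyclopentanone with diazoethane (builds ring B with C8–Me and C9=O).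
5. 5 ⇒ 2-methylcyclopentane-1,3-dione 1 + methyl vinyl ketone 2. Ring order: cyclopentane (bought) → ring A (proline aldol) → ring B (5→6 expansion) → butenolide attached intact.

Assumption: ethereal diazoethane (prepared beforehand from N-ethyl-N-nitrosourea) is treated as a reagent; the decalin is numbered as in labdanes (C10 carries the angular methyl, C4 the gem-dimethyl, C9 the side chain C11–C16; α = face opposite the C10 methyl).

**Route**

Step 1
Reactants: 1 2-methylcyclopentane-1,3-dione; 2 methyl vinyl ketone (but-3-en-2-one)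
Product: 3 2-methyl-2-(3-oxobutyl)cyclopentane-1,3-dione
Conditions: H2O, AcOH (cat.), 70 °C
Reagents that add atoms: none
Why: Michael addition of the acidic cyclic 1,3-dione to the enone gives the achiral triketone cleanly (no stereocentre formed).

Step 2
Reactants: 3 2-methyl-2-(3-oxobutyl)cyclopentane-1,3-dione
Product: 5 (7aS)-7a-methyl-2,3,7,7a-tetrahydro-1H-indene-1,5(6H)-dione [(S)-Hajos–Parrish ketone], via bicyclic ketol 4 (not isolated)
Conditions: L-proline (3 mol %), DMF, rt; then conc. H2SO4 (cat.), 95 °C; recrystallise to >99% ee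
Reagents that add atoms: none
Why: Hajos–Parrish–Eder–Sauer–Wiechert reaction, in which the L-proline enamine differentiates the two enantiotopic ring carbonyls in the intramolecular aldol and so sets the quaternary centre (future C10, β-methyl) as 7aS, followed by acid dehydration of the cis-ketol.

Step 3
Reactants: 5 (S)-Hajos–Parrish ketone
Product: 6 (2R,8aS)-2,8a-dimethyl-3,4,8,8a-tetrahydronaphthalene-1,6(2H,7H)-dione (8α,10β-dimethyl-Δ4-octalin-3,9-dione)
Conditions: CH3CHN2 (Et2O solution, 1.5 equiv, slow addition), Sc(OTf)3 (10 mol %), CH2Cl2, −78 °C; then DBU (cat.), rt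
Reagents that add atoms: diazoethane CC=[N+]=[N-]
Why: Lewis-acid-catalysed diazoalkane homologation (Tiffeneau–Demjanov-type ring expansion) in which diazoethane adds to the saturated cyclopentanone carbonyl rather than the less electrophilic enone, the less substituted CH2 migrates with loss of N2 (as in D-homoannulation of 17-keto steroids) to give the six-membered ring B with C9=O and C8–Me, and DBU equilibrates C8 to the equatorial 8α-methyl that avoids the syn-axial C10 methyl.

Step 4
Reactants: 6 8α,10β-dimethyl-Δ4-octalin-3,9-dione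
Product: 7 (2R,8aS)-2,5,5,8a-tetramethyl-3,5,8,8a-tetrahydronaphthalene-1,6(2H,7H)-dione (4,4,8α,10β-tetramethyl-Δ5-octalin-3,9-dione)
Conditions: KOt-Bu (2.1 equiv), t-BuOH–THF, 0 °C; MeI (3 equiv)
Reagents that add atoms: iodomethane CI
Why: Deconjugative α,α-dimethylation of the enone through its extended dienolate, where only 2.1 equiv of base is used so that the much less acidic, hindered C8–H next to the C9 ketone is at most reversibly deprotonated and reprotonated by t-BuOH (keeping the thermodynamic 8α-methyl) rather than alkylated.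

Step 5
Reactants: 7 4,4,8α,10β-tetramethyl-Δ5-octalin-3,9-dione
Product: 8 (2R,6S,8aS)-6-hydroxy-2,5,5,8a-tetramethyl-3,5,6,7,8,8a-hexahydronaphthalen-1(2H)-one (3β-hydroxy-4,4,8α,10β-tetramethyl-Δ5-octalin-9-one)
Conditions: NaBH4 (0.3 equiv), MeOH–CH2Cl2, −40 °C
Reagents that add atoms: none
Why: Chemoselective borohydride reduction in which hydride attacks the C3 ketone axially from the α-face (the β-face is blocked by the axial 4β-methyl) to give the equatorial 3β-alcohol, while the C9 ketone flanked by quaternary C10 and tertiary C8 reacts far more slowly at −40 °C.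

Step 6
Reactants: 8 3β-hydroxy-4,4,8α,10β-tetramethyl-Δ5-octalin-9-one
Product: 9 6β-acetoxy-5α-bromo-3β-hydroxy-4,4,8α,10β-tetramethyl-trans-decalin-9-one
Conditions: NBS (1.1 equiv), AcOH–CH2Cl2, 0 °C → rt, dark
Reagents that add atoms: N-bromosuccinimide O=C1CCC(=O)N1Br; acetic acid CC(=O)O
Why: Electrophilic bromoacetoxylation in which the bromonium ion forms on the open α-face and acetic acid opens it trans-diaxially at C6 from the β-face (Fürst–Plattner rule, as in Δ5-steroid bromohydrin formation), setting 5α-Br and 6β-OAc and placing the acetate on C6 only so that the 3-OH needs no protection.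

Step 7
Reactants: 9 6β-acetoxy-5α-bromo-3β-hydroxy-4,4,8α,10β-tetramethyl-trans-decalin-9-one
Product: 10 6β-acetoxy-3β-hydroxy-4,4,8α,10β-tetramethyl-5α-decalin-9-one (trans-fused)
Conditions: Bu3SnH (1.3 equiv), AIBN (cat.), PhH, 80 °C
Reagents that add atoms: none
Why: Radical chain hydrodebromination in which the tertiary C5 radical takes hydrogen from the α-face (the β-face is shielded by the C10 methyl, the 4β-methyl and the 6β-acetate), giving the trans-decalin with 5α-H under neutral conditions that leave ketone, acetate and alcohol untouched.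

Step 8
Reactants: 10 6β-acetoxy-3β-hydroxy-4,4,8α,10β-tetramethyl-5α-decalin-9-one
Product: 11 6β-acetoxy-4,4,8α,10β-tetramethyl-9-methylene-5α-decalin-3β-ol
Conditions: CH2Br2, Zn, TiCl4, THF–CH2Cl2, 0 °C → rt
Reagents that add atoms: dibromomethane BrCBr
Why: Takai–Lombardo methylenation, whose non-basic Zn/Ti gem-dimetallic reagent converts hindered, enolisable ketones to methylene compounds without epimerising C8 and tolerates the acetate and the free hydroxyl.

Step 9
Reactants: 11 6β-acetoxy-4,4,8α,10β-tetramethyl-9-methylene-5α-decalin-3β-ol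
Product: 12 9α,11-epoxide of 11 (spiro-oxirane at C9, oxygen on the α-face, C11 on the β-face)
Conditions: mCPBA, Na2HPO4, CH2Cl2, 0 °C
Reagents that add atoms: meta-chloroperoxybenzoic acid OOC(=O)c1cccc(Cl)c1
Why: Prilezhaev epoxidation in which the peracid approaches the exocyclic alkene axially from the α-face, anti to the adjacent axial C10 methyl, so the C9 oxygen is set α and C11 is left β-equatorial.

Step 10
Reactants: 12 9α,11-spiro-epoxide; 13 α-methylene-γ-butyrolactone (3-methylenedihydrofuran-2(3H)-one)
Product: 14 6β-acetoxy-3β,9α-dihydroxy-8α-methyl-labd-13-en-16,15-olide (target CNP0513254.1)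
Conditions: Co(dmgH)2(py)Cl (15 mol %), Zn dust (30 mol %), i-Pr2NEt (0.3 equiv), 13 (3 equiv, slow addition), MeOH–MeCN, 450 nm LEDs, 25 °C
Reagents that add atoms: none
Why: Proposed new method: cobaloxime(I) made by Zn reduction opens the epoxide by SN2 attack at the unsubstituted C11 (the C9–O bond and thus the 9α-configuration are untouched), blue light homolyses the 2-hydroxyalkyl–Co(III) bond, the primary C11 radical adds to the exocyclic CH2 of 13 to form C11–C12, and Co(II) abstracts a hydrogen atom from ring carbon C14 of the tertiary α-lactone radical (the same selectivity as cobaloxime catalytic chain transfer in methacrylate polymerisation) to give the conjugated endocyclic butenolide while Co(III)–H is deprotonated back to Co(I), with reversible Co–H addition funnelling any exocyclic alkylidene isomer to the more stable butenolide; the closest known reaction types are stoichiometric epoxide opening and photolytic radical chemistry of hydroxyalkylcobaloximes and cobalt-catalysed Heck-type couplings of alkyl halides or epoxides with styrenes.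

**Compound list**

1 | 2-methylcyclopentane-1,3-dione | CC1C(=O)CCC1=O | starting material
2 | methyl vinyl ketone | CC(=O)C=C | starting material
3 | 2-methyl-2-(3-oxobutyl)cyclopentane-1,3-dione | CC(=O)CCC1(C)C(=O)CCC1=O | intermediate
4 | (3aS,7aS)-3a-hydroxy-7a-methyl-2,3,3a,4,7,7a-hexahydro-1H-indene-1,5(6H)-dione (cis-ketol) | C[C@]12CCC(=O)C[C@@]1(O)CCC2=O | intermediate (not isolated)
5 | (7aS)-7a-methyl-2,3,7,7a-tetrahydro-1H-indene-1,5(6H)-dione | C[C@]12CCC(=O)C=C1CCC2=O | intermediate
6 | (2R,8aS)-2,8a-dimethyl-3,4,8,8a-tetrahydronaphthalene-1,6(2H,7H)-dione | C[C@@H]1CCC2=CC(=O)CC[C@]2(C)C1=O | intermediate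
7 | (2R,8aS)-2,5,5,8a-tetramethyl-3,5,8,8a-tetrahydronaphthalene-1,6(2H,7H)-dione | C[C@@H]1CC=C2C(C)(C)C(=O)CC[C@]2(C)C1=O | intermediate
8 | (2R,6S,8aS)-6-hydroxy-2,5,5,8a-tetramethyl-3,5,6,7,8,8a-hexahydronaphthalen-1(2H)-one | C[C@@H]1CC=C2C(C)(C)[C@@H](O)CC[C@]2(C)C1=O | intermediate
9 | 6β-acetoxy-5α-bromo-3β-hydroxy-4,4,8α,10β-tetramethyl-trans-decalin-9-one | CC(=O)O[C@@H]1C[C@@H](C)C(=O)[C@@]2(C)CC[C@H](O)C(C)(C)[C@]12Br | intermediate
10 | 6β-acetoxy-3β-hydroxy-4,4,8α,10β-tetramethyl-5α-decalin-9-one | CC(=O)O[C@@H]1C[C@@H](C)C(=O)[C@@]2(C)CC[C@H](O)C(C)(C)[C@H]12 | intermediate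
11 | 6β-acetoxy-4,4,8α,10β-tetramethyl-9-methylene-5α-decalin-3β-ol | CC(=O)O[C@@H]1C[C@@H](C)C(=C)[C@@]2(C)CC[C@H](O)C(C)(C)[C@H]12 | intermediate
12 | 9α,11-epoxide of 11 (spiro-oxirane, O α) | CC(=O)O[C@@H]1C[C@@H](C)[C@]3(CO3)[C@@]2(C)CC[C@H](O)C(C)(C)[C@H]12 | intermediate
13 | α-methylene-γ-butyrolactone | C=C1CCOC1=O | starting material
14 | 6β-acetoxy-3β,9α-dihydroxy-8α-methyl-labd-13-en-16,15-olide | CC(=O)O[C@@H]1C[C@@H](C)[C@](O)(CCC2=CCOC2=O)[C@@]2(C)CC[C@H](O)C(C)(C)[C@H]12 | target

**Step count**

Total steps: 10. Longest linear sequence: 10 (1 → 14; 13 is bought and enters in the last step).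

**Three steps most likely to fail**

Step 10 (new reaction). The hindered epoxide may be opened slowly by Co(I), 13 may oligomerise or be isomerised by Co–H, and some exocyclic alkylidene lactone may form. Fallback with known chemistry, setting out from 12 and coming back at 14: treat 12 with dimethylsulfonium methylide (Me3S+ I−, n-BuLi, THF, −10 °C → rt), which opens the epoxide at C11 and eliminates to give the tertiary allylic alcohol 6β-acetoxy-9β-vinyl-4,4,8α,10β-tetramethyl-5α-decalin-3β,9α-diol F4. Hydroborate the vinyl group with 9-BBN (THF, rt) to the B-alkyl-9-BBN adduct of the vinyl carbinol F5, used without isolation. Couple this in a B-alkyl Suzuki–Miyaura reaction with commercial 3-bromo-2(5H)-furanone (Pd(dppf)Cl2, AsPh3, Cs2CO3, DMF–H2O, rt) to reach 14.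

Step 3 (ring expansion). Diazoethane may add to the enone (pyrazoline or conjugate attack), the quaternary carbon may migrate in part, or the product may be homologated again. Fallback setting out from 5 and coming back at 7: homologate 5 with the acceptor-stabilised methyl 2-diazopropanoate (BF3·OEt2, CH2Cl2, −20 °C), a better-controlled insertion that gives the α-methyl β-keto ester methyl 8,10β-dimethyl-3,9-dioxo-Δ4-octalin-8-carboxylate F1. Its quaternary C8 cannot be over-alkylated, so the KOt-Bu/MeI gem-dimethylation can be run on it directly to give methyl 4,4,8,10β-tetramethyl-3,9-dioxo-Δ5-octalin-8-carboxylate F2. Krapcho dealkoxycarbonylation (LiCl, wet DMSO, 150 °C) then delivers 7 with the thermodynamic 8α-methyl. This detour costs one step and also removes the C8 over-alkylation risk of step 4.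

Step 8 (methylenation). The C9 ketone is flanked by a quaternary and a tertiary carbon and may not react with the Zn/Ti reagent. Fallback setting out from 10 and coming back at 11: a two-stage Peterson olefination. Add the small, non-basic organocerium reagent from Me3SiCH2Li/CeCl3 (THF, −78 °C), which attacks from the α-face to give the β-hydroxysilane 6β-acetoxy-9α-(trimethylsilylmethyl)-4,4,8α,10β-tetramethyl-5α-decalin-3β,9β-diol F3. Acid-promoted elimination (TsOH cat., CH2Cl2, rt) then gives only the exocyclic alkene 11; the C9 configuration of F3 is irrelevant because it is lost on elimination.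

**Further compounds**

F1 | step 3 | methyl 8,10β-dimethyl-3,9-dioxo-Δ4-octalin-8-carboxylate (C8 epimers both usable, 8β-ester drawn) | COC(=O)[C@@]1(C)CCC2=CC(=O)CC[C@]2(C)C1=O
F2 | step 3 | methyl 4,4,8,10β-tetramethyl-3,9-dioxo-Δ5-octalin-8-carboxylate (8β-ester drawn) | COC(=O)[C@@]1(C)CC=C2C(C)(C)C(=O)CC[C@]2(C)C1=O
F3 | step 8 | 6β-acetoxy-9α-(trimethylsilylmethyl)-4,4,8α,10β-tetramethyl-5α-decalin-3β,9β-diol | CC(=O)O[C@@H]1C[C@@H](C)[C@@](O)(C[Si](C)(C)C)[C@@]2(C)CC[C@H](O)C(C)(C)[C@H]12
F4 | step 10 | 6β-acetoxy-9β-vinyl-4,4,8α,10β-tetramethyl-5α-decalin-3β,9α-diol | CC(=O)O[C@@H]1C[C@@H](C)[C@](O)(C=C)[C@@]2(C)CC[C@H](O)C(C)(C)[C@H]12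
F5 | step 10 | B-alkyl-9-BBN adduct of the vinyl carbinol (boron on C12) | CC(=O)O[C@@H]1C[C@@H](C)[C@](O)(CCB3C4CCCC3CCC4)[C@@]2(C)CC[C@H](O)C(C)(C)[C@H]12
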